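**Retrosynthetic overview**
1. Target 7 ⇒ 6,7,8,4'-tetramethoxyflavone 5 by disconnecting the C5–O bond (ketone-directed C–H hydroxylation, last step).
2. 5 ⇒ open-chain 1,3-diketone 4 by disconnecting the O1–C8a aryl–oxygen bond (dehydrogenative aryl C–H/enol O–H cyclisation; key step, new). Ring C is the only ring formed.
3. 4 ⇒ 3',4',5'-trimethoxyacetophenone 1 + methyl 4-methoxybenzoate 2 (Claisen condensation); rings A and B are bought.
4. Logic: the two equivalent ortho C–H bonds of the trimethoxyphenyl ketone become the two C–O bonds, O1–C8a first and C5–OH second.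

Assumption: the target has no stereocentre and no stereogenic double bond, so there is no enantiomer to select; the route gives the single achiral compound shown.

**Step 1**
Reactants: 1 3',4',5'-trimethoxyacetophenone; 2 methyl 4-methoxybenzoate
Product: 4 1-(4-methoxyphenyl)-3-(3,4,5-trimethoxyphenyl)propane-1,3-dione, via sodium diketonate 3 (not isolated)
Conditions: NaH (2.5 equiv), THF, 0 °C to reflux, 6 h; then 1 M HCl, 0 °C
Reagents that add atoms: none
Why: Crossed Claisen condensation in which the methyl ketone enolate is acylated by the non-enolisable ester and the equilibrium is pulled over by irreversible formation of the chelated sodium diketonate 3; no stereocentre is formed.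

**Step 2**
Reactants: 4 1-(4-methoxyphenyl)-3-(3,4,5-trimethoxyphenyl)propane-1,3-dione
Product: 5 6,7,8-trimethoxy-2-(4-methoxyphenyl)-4H-chromen-4-one
Conditions: constant-current electrolysis (undivided cell, graphite anode, Pt cathode, 5 mA cm−2, 2.2 F mol−1), Bu4NBF4 (0.1 M), 1,1,1,3,3,3-hexafluoropropan-2-ol (HFIP)/CH2Cl2 4:1, 25 °C
Reagents that add atoms: none
Why: Proposed new method: anodic one-electron oxidation of the enol of 4 in HFIP, which stabilises radical cations, puts the hole on the trimethoxyphenyl ring, and the distal enol oxygen then attacks C2' in a six-membered closure, because that carbon is para to one methoxy group, ortho to another and β to the aryl ketone, whereas the anisyl ring offers only a carbon meta to its methoxy group; loss of a second electron and a proton rearomatises to the pyranone while HFIP is reduced to H2 at the cathode, and the charge is capped to limit over-oxidation of 5; the closest known reaction type is the oxidative enol-oxygen/arene C–H cyclisation that gives benzofurans and coumestans (FeCl3 or anode) and the dehydrogenative lactonisation of biaryl-2-carboxylic acids, not yet shown for closing a γ-pyranone ring from an open 1,3-diaryl-1,3-diketone; no stereocentre is formed.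

**Step 3**
Reactants: 5 6,7,8-trimethoxy-2-(4-methoxyphenyl)-4H-chromen-4-one
Product: 7 5-hydroxy-6,7,8-trimethoxy-2-(4-methoxyphenyl)-4H-chromen-4-one, via aryl trifluoroacetate 6 (not isolated)
Conditions: [RuCl2(p-cymene)]2 (5 mol%), PhI(OCOCF3)2 (1.5 equiv), trifluoroacetic acid/trifluoroacetic anhydride 4:1, 80 °C, 6 h; then H2O, rt
Reagents that add atoms: [bis(trifluoroacetoxy)iodo]benzene, O=C(OI(OC(=O)C(F)(F)F)c1ccccc1)C(F)(F)F (one trifluoroacetate oxygen becomes the C5 oxygen)
Why: Ketone-directed ruthenium-catalysed ortho C–H hydroxylation, in which the C4 carbonyl steers cycloruthenation to C5, the only C–H it can reach through a five-membered ruthenacycle; oxidation by the trivalent iodine reagent and C–O reductive elimination give trifluoroacetate 6, which is shielded from over-oxidation until water frees the chelated phenol; no stereocentre is formed.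

**Compound list**
1 | 3',4',5'-trimethoxyacetophenone, 1-(3,4,5-trimethoxyphenyl)ethan-1-one | CC(=O)c1cc(OC)c(OC)c(OC)c1 | starting material
2 | methyl 4-methoxybenzoate | COC(=O)c1ccc(OC)cc1 | starting material
3 | sodium (Z)-1-(4-methoxyphenyl)-3-oxo-3-(3,4,5-trimethoxyphenyl)prop-1-en-1-olate (sodium diketonate, not isolated) | [Na+].[O-]/C(=C\C(=O)c1cc(OC)c(OC)c(OC)c1)c1ccc(OC)cc1 | intermediate
4 | 1-(4-methoxyphenyl)-3-(3,4,5-trimethoxyphenyl)propane-1,3-dione (mainly enol in solution) | COc1ccc(cc1)C(=O)CC(=O)c1cc(OC)c(OC)c(OC)c1 | intermediate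
5 | 6,7,8-trimethoxy-2-(4-methoxyphenyl)-4H-chromen-4-one | COc1ccc(-c2cc(=O)c3cc(OC)c(OC)c(OC)c3o2)cc1 | intermediate
6 | 6,7,8-trimethoxy-2-(4-methoxyphenyl)-4-oxo-4H-chromen-5-yl trifluoroacetate (not isolated) | COc1ccc(-c2cc(=O)c3c(OC(=O)C(F)(F)F)c(OC)c(OC)c(OC)c3o2)cc1 | intermediate
7 | 5-hydroxy-6,7,8-trimethoxy-2-(4-methoxyphenyl)-4H-chromen-4-one | COc1ccc(-c2cc(=O)c3c(O)c(OC)c(OC)c(OC)c3o2)cc1 | target

**Totals**
Total step count: 3. Longest linear sequence: 3 steps (1 → 4 → 5 → 7).

**Steps most likely to fail**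

Step 2 (proposed new cyclisation). Risks are oxidation at the enol α-carbon instead of the ring, over-oxidation of 5, or poor conversion because the aryl ketone raises the oxidation potential. The fallback uses known chemistry, sets out from 1 and comes back at 5. Ring bromination of 1 with N-bromosuccinimide (1.05 equiv, MeCN, rt) gives 1-(2-bromo-3,4,5-trimethoxyphenyl)ethan-1-one F1. Claisen condensation of F1 with 2 (NaH, THF, reflux; then HCl) gives 1-(2-bromo-3,4,5-trimethoxyphenyl)-3-(4-methoxyphenyl)propane-1,3-dione F2. Intramolecular Ullmann-type O-arylation of its enolate (CuI 10 mol%, 1,10-phenanthroline 20 mol%, K2CO3, DMF, 110 °C) closes the same O1–C8a bond and gives 5.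

Step 3 (C5–H hydroxylation). The C–H is flanked by the 6-methoxy group, and the electron-rich ring may be oxidatively demethylated towards a 5,8-quinone. The fallback sets out from 1 and comes back at 7, using halogen in place of both C–H oxygenations. Twofold ring bromination of 1 (N-bromosuccinimide 2.2 equiv, MeCN, 50 °C) gives 1-(2,6-dibromo-3,4,5-trimethoxyphenyl)ethan-1-one F3. Claisen condensation with 2 (NaH, THF, reflux; then HCl) gives 1-(2,6-dibromo-3,4,5-trimethoxyphenyl)-3-(4-methoxyphenyl)propane-1,3-dione F4. Copper-catalysed O-arylation (CuI, 1,10-phenanthroline, K2CO3, DMF, 110 °C) displaces one of the two equivalent bromides and gives 5-bromo-6,7,8-trimethoxy-2-(4-methoxyphenyl)-4H-chromen-4-one F5. Palladium-catalysed hydroxylation of the aryl bromide (Pd2(dba)3, tBuXPhos, KOH, dioxane/H2O, 80 °C; then HCl) gives 7.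

Step 1 (Claisen condensation). Risks are incomplete acylation or self-condensation of 1. The fallback sets out from 1 and comes back at 4. Claisen–Schmidt condensation of 1 with 4-methoxybenzaldehyde (KOH, EtOH, rt) gives the chalcone (E)-3-(4-methoxyphenyl)-1-(3,4,5-trimethoxyphenyl)prop-2-en-1-one F6. Weitz–Scheffer epoxidation (30% H2O2, NaOH, MeOH, 0 °C) gives the racemic trans-epoxy ketone [(2R*,3S*)-3-(4-methoxyphenyl)oxiran-2-yl](3,4,5-trimethoxyphenyl)methanone F7. Isomerisation of the α,β-epoxy ketone to the β-diketone under zerovalent palladium catalysis (Pd(PPh3)4 5 mol%, dppe 5 mol%, toluene, 110 °C) gives 4.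

**Further compounds**
F1 | step 2 | 1-(2-bromo-3,4,5-trimethoxyphenyl)ethan-1-one | CC(=O)c1cc(OC)c(OC)c(OC)c1Br
F2 | step 2 | 1-(2-bromo-3,4,5-trimethoxyphenyl)-3-(4-methoxyphenyl)propane-1,3-dione | COc1ccc(cc1)C(=O)CC(=O)c1cc(OC)c(OC)c(OC)c1Br
F3 | step 3 | 1-(2,6-dibromo-3,4,5-trimethoxyphenyl)ethan-1-one | CC(=O)c1c(Br)c(OC)c(OC)c(OC)c1Br
F4 | step 3 | 1-(2,6-dibromo-3,4,5-trimethoxyphenyl)-3-(4-methoxyphenyl)propane-1,3-dione | COc1ccc(cc1)C(=O)CC(=O)c1c(Br)c(OC)c(OC)c(OC)c1Br
F5 | step 3 | 5-bromo-6,7,8-trimethoxy-2-(4-methoxyphenyl)-4H-chromen-4-one | COc1ccc(-c2cc(=O)c3c(Br)c(OC)c(OC)c(OC)c3o2)cc1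
F6 | step 1 | (E)-3-(4-methoxyphenyl)-1-(3,4,5-trimethoxyphenyl)prop-2-en-1-one | COc1ccc(/C=C/C(=O)c2cc(OC)c(OC)c(OC)c2)cc1
F7 | step 1 | [(2R*,3S*)-3-(4-methoxyphenyl)oxiran-2-yl](3,4,5-trimethoxyphenyl)methanone, racemic trans, one enantiomer drawn | COc1ccc([C@@H]2O[C@H]2C(=O)c2cc(OC)c(OC)c(OC)c2)cc1
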